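## Retrosynthetic overview

1. Numbering is that of the target (five-membered ring C1–C2–C3–C3a–C8a; seven-membered ring C3a–C4–C5–C6–C7–C8–C8a). The C4 aroyl and C8 tigloyl esters are cut last; the C4 alcohol comes from a hydroxyl-directed reduction of a C4 ketone, and the C3 carbinol from isopropyl addition to a C3 ketone.
2. The C8 allylic alcohol with the C6=C7 alkene is the ene product of a C7=C8 alkene carrying C6–H. The seven-membered ring is thereby traced to a cyclohepta-1,4-diene (C3a=C4 silyl enol ether and C7=C8) with the quaternary C8a between the two alkenes.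
3. Enabling feature: in that ring the C5–C6 bond lies opposite C8a, between an enol-ether carbon (C4) and an allylic carbon (C6). This is the retron of a cis-divinylcyclopropane (Cope) rearrangement of the cyclopropane C3a–C8a–C8, and the C3 carbonyl on C3a makes C3a a donor/acceptor carbenoid carbon tethered (C3–C2–C1) to the C8a=C8 alkene.
4. Ring order: five-membered ring and cyclopropane by intramolecular cyclopropanation, then the seven-membered ring by C5–C6 bond formation in the same flask, from an acyclic siloxyvinyl diazoketone (pentane-2,4-dione plus a dienyl bromide). A temporary C4/C8 transannular ketal ring later fixes the cis ring fusion and guides the isopropyl addition.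

Key step: step 7

Assumption: Rh2(S-PTAD)4 is taken to give the (3aS) enantiomer of 11 (C8a R in the target); if the sense of induction is opposite, Rh2(R-PTAD)4 is used instead.

Atom numbers in the Why lines are those of the target.

## Route

Step 1
Reactants: 1 (E)-but-2-enal; 2 ethyl 2-(triphenyl-λ5-phosphanylidene)propanoate
Product: 3 ethyl (2E,4E)-2-methylhexa-2,4-dienoate
Conditions: CH2Cl2, rt
Reagents that add atoms: none
Why: Wittig olefination with a stabilised ylide should give the (2E) trisubstituted enoate while the (E) alkene of 1 is retained.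

Step 2
Reactants: 3 ethyl (2E,4E)-2-methylhexa-2,4-dienoate
Product: 4 (2E,4E)-2-methylhexa-2,4-dien-1-ol
Conditions: iBu2AlH (2.2 equiv), CH2Cl2, −78 °C
Reagents that add atoms: none
Why: Hydride reduction of the ester by iBu2AlH proceeds by 1,2-addition and leaves the diene untouched.

Step 3
Reactants: 4 (2E,4E)-2-methylhexa-2,4-dien-1-ol
Product: 5 (2E,4E)-1-bromo-2-methylhexa-2,4-diene
Conditions: PBr3 (0.4 equiv), Et2O, 0 °C, used crude
Reagents that add atoms: phosphorus tribromide, BrP(Br)Br
Why: Bromination of the primary allylic alcohol via its bromophosphite (SN2) should keep both alkene geometries, the conjugated primary bromide being the favoured allylic isomer.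

Step 4
Reactants: 6 pentane-2,4-dione; 5 (2E,4E)-1-bromo-2-methylhexa-2,4-diene
Product: 7 (7E,9E)-7-methylundeca-7,9-diene-2,4-dione
Conditions: LiN(iPr)2 (2.1 equiv), THF, −78 to 0 °C; then 5, −78 to 0 °C
Reagents that add atoms: none
Why: Alkylation of the 1,3-diketone dianion occurs at its terminal carbanion by SN2 attack on the primary allylic bromide, which forms the C1–C2 bond.

Step 5
Reactants: 7 (7E,9E)-7-methylundeca-7,9-diene-2,4-dione
Product: 8 (7E,9E)-3-diazo-7-methylundeca-7,9-diene-2,4-dione
Conditions: 4-acetamidobenzenesulfonyl azide, Et3N, MeCN, 0 °C to rt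
Reagents that add atoms: 4-acetamidobenzenesulfonyl azide, CC(=O)Nc1ccc(cc1)S(=O)(=O)N=[N+]=[N-]
Why: Regitz diazo transfer to the doubly activated methylene of the 1,3-diketone.

Step 6
Reactants: 8 (7E,9E)-3-diazo-7-methylundeca-7,9-diene-2,4-dione
Product: 9 (7E,9E)-2-[(tert-butyldimethylsilyl)oxy]-3-diazo-7-methylundeca-1,7,9-trien-4-one
Conditions: LiN(iPr)2 (1.05 equiv), THF, −78 °C; then TBSOTf, −78 °C
Reagents that add atoms: tert-butyldimethylsilyl trifluoromethanesulfonate, CC(C)(C)[Si](C)(C)OS(=O)(=O)C(F)(F)F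
Why: Kinetic enolisation by the hindered amide base should take the methyl group rather than the methylene of the tether, and O-silylation then gives the siloxyvinyl diazoketone (enol silyl ether formation as used for diazoacetoacetates), the second carbonyl keeping the diazo group acceptor-stabilised.

Step 7
Reactants: 9 (7E,9E)-2-[(tert-butyldimethylsilyl)oxy]-3-diazo-7-methylundeca-1,7,9-trien-4-one
Product: 11 (3aS,6S)-8-[(tert-butyldimethylsilyl)oxy]-3a,6-dimethyl-3,3a,6,7-tetrahydroazulen-1(2H)-one, via cis-divinylcyclopropane 10 (not isolated)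
Conditions: Rh2(S-PTAD)4 (dirhodium tetrakis[(S)-(1-adamantyl)(N-phthalimido)acetate], 1 mol %), hexanes, 0 °C to rt, slow addition of 9; then toluene, 110 °C
Reagents that add atoms: none
Why: The chiral dirhodium carboxylate converts 9 into a donor/acceptor (siloxyvinyl/acyl) carbenoid at C3a, which adds to the proximal trisubstituted C8a=C8 alkene through the three-carbon tether, closing the five-membered ring and the cyclopropane C3a–C8a–C8 stereospecifically, so that the (E)-propenyl group on C8 is exo and cis to the siloxyvinyl group on C3a (10). On warming, this cis-divinylcyclopropane undergoes a [3,3]-sigmatropic (Cope) shift through the boat transition state, forming C5–C6 and cleaving C3a–C8, which closes the seven-membered ring as a cyclohepta-1,4-diene and leaves C4 as a silyl enol ether. The closest known reaction type is the tandem cyclopropanation/Cope rearrangement (formal [4+3] cycloaddition) of siloxyvinyl diazo carbonyl compounds with dienes, including its intramolecular and enantioselective variants with chiral dirhodium carboxylates. C8a is set by catalyst-controlled face selection in the carbenoid addition, and C6 follows from it through the stereospecific boat transition state, the (E)-propenyl geometry placing C6–H on the face of the angular methyl group. The step needs addition to the C8a=C8 alkene rather than the distal C6=C7 alkene, which the five-membered-ring tether secures, and a cis-divinyl arrangement, which the (7E) geometry of 9 secures; heating is expected to be needed because the angular methyl group is syn to both vinyl groups.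

Step 8
Reactants: 11 (3aS,6S)-8-[(tert-butyldimethylsilyl)oxy]-3a,6-dimethyl-3,3a,6,7-tetrahydroazulen-1(2H)-one
Product: 13 (3aR,4R)-8-[(tert-butyldimethylsilyl)oxy]-4-hydroxy-3a,6-dimethyl-3,3a,4,7-tetrahydroazulen-1(2H)-one, via allylic hydroperoxide 12 (not isolated)
Conditions: O2, tetraphenylporphyrin (cat.), visible light, CH2Cl2, 0 °C, run to partial conversion; then PPh3, 0 °C to rt
Reagents that add atoms: dioxygen, O=O
Why: Schenck ene reaction: singlet oxygen can only abstract C6–H (the sole allylic hydrogen), so it bonds suprafacially to C8 on the face of the angular methyl group and moves the alkene to C6=C7; PPh3 then reduces the hydroperoxide, and the electron-poor vinylogous silyl ester should not react.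

Step 9
Reactants: 13 (3aR,4R)-8-[(tert-butyldimethylsilyl)oxy]-4-hydroxy-3a,6-dimethyl-3,3a,4,7-tetrahydroazulen-1(2H)-one
Product: 14 8-methoxy-3a,6-dimethyl-3,3a,4,7,8,8a-hexahydro-4,8-epoxyazulen-1(2H)-one (epoxy bridge, 3a-methyl and 8a-H on one face)
Conditions: pyridinium p-toluenesulfonate (cat.), MeOH, rt
Reagents that add atoms: methanol, CO
Why: Acid-catalysed transannular ketalisation (the C8 hydroxyl adds to C4 of the protonated vinylogous silyl ester, methanol replaces the silyloxy group); because C3a is epimerisable at this stage and a cyclopentanone can only be cis-fused on the eclipsed two-carbon bridge of the 8-oxabicyclo[3.2.1]octene, C3a–H is set cis to the angular methyl group under thermodynamic control.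

Step 10
Reactants: 14 8-methoxy-3a,6-dimethyl-3,3a,4,7,8,8a-hexahydro-4,8-epoxyazulen-1(2H)-one; 15 isopropylmagnesium chloride
Product: 16 8-methoxy-3a,6-dimethyl-1-(propan-2-yl)-1,2,3,3a,4,7,8,8a-octahydro-4,8-epoxyazulen-1-ol (isopropyl cis to 8a-H and 3a-methyl)
Conditions: LaCl3·2LiCl (1 equiv), THF, 0 °C
Reagents that add atoms: none
Why: Lanthanide-promoted Grignard 1,2-addition (suppressing enolisation and reduction) should occur on the exposed face of the endo-fused cyclopentanone, away from the oxabicyclic cage, placing the isopropyl group cis to C3a–H and the C3 hydroxyl towards the seven-membered ring.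

Step 11
Reactants: 16 8-methoxy-3a,6-dimethyl-1-(propan-2-yl)-1,2,3,3a,4,7,8,8a-octahydro-4,8-epoxyazulen-1-ol
Product: 17 (3R,3aR,8R,8aR)-3,8-dihydroxy-6,8a-dimethyl-3-(propan-2-yl)-2,3,3a,5,8,8a-hexahydroazulen-4(1H)-one
Conditions: pyridinium p-toluenesulfonate (cat.), acetone/H2O, 40 °C
Reagents that add atoms: water, O
Why: Mild acid hydrolysis of the mixed ketal through the ring-opened methoxy-oxocarbenium ion releases the C4 ketone and the C8 alcohol without touching a stereocentre, C3a staying cis-fused because the C4 carbonyl is then trans to the isopropyl group.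

Step 12
Reactants: 17 (3R,3aR,8R,8aR)-3,8-dihydroxy-6,8a-dimethyl-3-(propan-2-yl)-2,3,3a,5,8,8a-hexahydroazulen-4(1H)-one; 18 (2E)-2-methylbut-2-enoyl chloride
Product: 19 (3R,3aR,8R,8aR)-3-hydroxy-6,8a-dimethyl-4-oxo-3-(propan-2-yl)-1,2,3,3a,4,5,8,8a-octahydroazulen-8-yl (2E)-2-methylbut-2-enoate
Conditions: Et3N, DMAP (cat.), CH2Cl2, 0 °C to rt
Reagents that add atoms: none
Why: DMAP-catalysed acylation should take the secondary allylic alcohol only, the tertiary alcohol being unreactive, and it draws the hydroxy ketone out of any ring-chain (hemiketal) equilibrium.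

Step 13
Reactants: 19 (3R,3aR,8R,8aR)-3-hydroxy-6,8a-dimethyl-4-oxo-3-(propan-2-yl)-1,2,3,3a,4,5,8,8a-octahydroazulen-8-yl (2E)-2-methylbut-2-enoate
Product: 20 (3R,3aS,4S,8R,8aR)-3,4-dihydroxy-6,8a-dimethyl-3-(propan-2-yl)-1,2,3,3a,4,5,8,8a-octahydroazulen-8-yl (2E)-2-methylbut-2-enoate
Conditions: Me4NBH(OAc)3, MeCN/AcOH (1:1), −30 to 0 °C
Reagents that add atoms: none
Why: Evans–Saksena hydroxyl-directed reduction: boron bound to the tertiary C3 hydroxyl delivers hydride to the face of the C4 ketone that is turned towards the five-membered ring, giving the C4 alcohol cis to C3a–H, while the unsaturated ester is inert.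

Step 14
Reactants: 20 (3R,3aS,4S,8R,8aR)-3,4-dihydroxy-6,8a-dimethyl-3-(propan-2-yl)-1,2,3,3a,4,5,8,8a-octahydroazulen-8-yl (2E)-2-methylbut-2-enoate; 21 4-[(tert-butyldimethylsilyl)oxy]benzoic acid
Product: 22 (3R,3aS,4S,8R,8aR)-3-hydroxy-6,8a-dimethyl-8-{[(2E)-2-methylbut-2-enoyl]oxy}-3-(propan-2-yl)-1,2,3,3a,4,5,8,8a-octahydroazulen-4-yl 4-[(tert-butyldimethylsilyl)oxy]benzoate
Conditions: DCC, DMAP, CH2Cl2, rt
Reagents that add atoms: none
Why: Steglich esterification of the secondary C4 alcohol, the tertiary C3 alcohol being too hindered to react and the phenol being masked.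

Step 15
Reactants: 22 (3R,3aS,4S,8R,8aR)-3-hydroxy-6,8a-dimethyl-8-{[(2E)-2-methylbut-2-enoyl]oxy}-3-(propan-2-yl)-1,2,3,3a,4,5,8,8a-octahydroazulen-4-yl 4-[(tert-butyldimethylsilyl)oxy]benzoate
Product: 23 (3R,3aS,4S,8R,8aR)-3-hydroxy-6,8a-dimethyl-8-{[(2E)-2-methylbut-2-enoyl]oxy}-3-(propan-2-yl)-1,2,3,3a,4,5,8,8a-octahydroazulen-4-yl 4-hydroxybenzoate
Conditions: HF·pyridine, THF/pyridine, 0 °C
Reagents that add atoms: none
Why: Fluoride cleavage of the aryl silyl ether is fast and should leave both esters and the tertiary alcohol intact.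

## Compound list

1 | (E)-but-2-enal | C/C=C/C=O | starting material
2 | ethyl 2-(triphenyl-λ5-phosphanylidene)propanoate | CCOC(=O)C(C)=P(c1ccccc1)(c1ccccc1)c1ccccc1 | starting material
3 | ethyl (2E,4E)-2-methylhexa-2,4-dienoate | CCOC(=O)/C(C)=C/C=C/C | intermediate
4 | (2E,4E)-2-methylhexa-2,4-dien-1-ol | OC/C(C)=C/C=C/C | intermediate
5 | (2E,4E)-1-bromo-2-methylhexa-2,4-diene | BrC/C(C)=C/C=C/C | intermediate
6 | pentane-2,4-dione | CC(=O)CC(C)=O | starting material
7 | (7E,9E)-7-methylundeca-7,9-diene-2,4-dione | CC(=O)CC(=O)CC/C(C)=C/C=C/C | intermediate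
8 | (7E,9E)-3-diazo-7-methylundeca-7,9-diene-2,4-dione | CC(=O)C(=[N+]=[N-])C(=O)CC/C(C)=C/C=C/C | intermediate
9 | (7E,9E)-2-[(tert-butyldimethylsilyl)oxy]-3-diazo-7-methylundeca-1,7,9-trien-4-one | C=C(O[Si](C)(C)C(C)(C)C)C(=[N+]=[N-])C(=O)CC/C(C)=C/C=C/C | intermediate
10 | 1-{1-[(tert-butyldimethylsilyl)oxy]ethenyl}-5-methyl-6-[(E)-prop-1-enyl]bicyclo[3.1.0]hexan-2-one, propenyl exo and cis on the cyclopropane to the siloxyvinyl and 5-methyl groups | O=C1CC[C@@]2(C)[C@H](/C=C/C)[C@@]12C(=C)O[Si](C)(C)C(C)(C)C | intermediate (not isolated)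
11 | (3aS,6S)-8-[(tert-butyldimethylsilyl)oxy]-3a,6-dimethyl-3,3a,6,7-tetrahydroazulen-1(2H)-one, 6-H cis to 3a-methyl | CC(C)(C)[Si](C)(C)OC1=C2C(=O)CC[C@@]2(C)C=C[C@@H](C)C1 | intermediate
12 | (3aR,4R)-8-[(tert-butyldimethylsilyl)oxy]-4-hydroperoxy-3a,6-dimethyl-3,3a,4,7-tetrahydroazulen-1(2H)-one | OO[C@@H]1C=C(C)CC(O[Si](C)(C)C(C)(C)C)=C2C(=O)CC[C@@]12C | intermediate (not isolated)
13 | (3aR,4R)-8-[(tert-butyldimethylsilyl)oxy]-4-hydroxy-3a,6-dimethyl-3,3a,4,7-tetrahydroazulen-1(2H)-one, hydroxyl cis to 3a-methyl | O[C@@H]1C=C(C)CC(O[Si](C)(C)C(C)(C)C)=C2C(=O)CC[C@@]12C | intermediate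
14 | 8-methoxy-3a,6-dimethyl-3,3a,4,7,8,8a-hexahydro-4,8-epoxyazulen-1(2H)-one, epoxy bridge, 3a-methyl and 8a-H on one face | CO[C@@]12CC(C)=C[C@@H](O1)[C@]3(C)CCC(=O)[C@H]23 | intermediate
15 | isopropylmagnesium chloride | CC(C)[Mg]Cl | starting material
16 | 8-methoxy-3a,6-dimethyl-1-(propan-2-yl)-1,2,3,3a,4,7,8,8a-octahydro-4,8-epoxyazulen-1-ol, isopropyl cis to 8a-H and 3a-methyl | CO[C@@]12CC(C)=C[C@@H](O1)[C@]3(C)CC[C@@](O)(C(C)C)[C@H]23 | intermediate
17 | (3R,3aR,8R,8aR)-3,8-dihydroxy-6,8a-dimethyl-3-(propan-2-yl)-2,3,3a,5,8,8a-hexahydroazulen-4(1H)-one | O[C@@H]1C=C(C)CC(=O)[C@@H]2[C@@]1(C)CC[C@@]2(O)C(C)C | intermediate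
18 | (2E)-2-methylbut-2-enoyl chloride (tigloyl chloride) | C/C=C(\C)C(Cl)=O | starting material
19 | (3R,3aR,8R,8aR)-3-hydroxy-6,8a-dimethyl-4-oxo-3-(propan-2-yl)-1,2,3,3a,4,5,8,8a-octahydroazulen-8-yl (2E)-2-methylbut-2-enoate | C/C=C(\C)C(=O)O[C@@H]1C=C(C)CC(=O)[C@@H]2[C@@]1(C)CC[C@@]2(O)C(C)C | intermediate
20 | (3R,3aS,4S,8R,8aR)-3,4-dihydroxy-6,8a-dimethyl-3-(propan-2-yl)-1,2,3,3a,4,5,8,8a-octahydroazulen-8-yl (2E)-2-methylbut-2-enoate | C/C=C(\C)C(=O)O[C@@H]1C=C(C)C[C@H](O)[C@@H]2[C@@]1(C)CC[C@@]2(O)C(C)C | intermediate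
21 | 4-[(tert-butyldimethylsilyl)oxy]benzoic acid | CC(C)(C)[Si](C)(C)Oc1ccc(cc1)C(O)=O | starting material
22 | (3R,3aS,4S,8R,8aR)-3-hydroxy-6,8a-dimethyl-8-{[(2E)-2-methylbut-2-enoyl]oxy}-3-(propan-2-yl)-1,2,3,3a,4,5,8,8a-octahydroazulen-4-yl 4-[(tert-butyldimethylsilyl)oxy]benzoate | C/C=C(\C)C(=O)O[C@@H]1C=C(C)C[C@H](OC(=O)c2ccc(O[Si](C)(C)C(C)(C)C)cc2)[C@@H]2[C@@]1(C)CC[C@@]2(O)C(C)C | intermediate
23 | (3R,3aS,4S,8R,8aR)-3-hydroxy-6,8a-dimethyl-8-{[(2E)-2-methylbut-2-enoyl]oxy}-3-(propan-2-yl)-1,2,3,3a,4,5,8,8a-octahydroazulen-4-yl 4-hydroxybenzoate | C/C=C(\C)C(=O)O[C@@H]1C=C(C)C[C@H](OC(=O)c2ccc(O)cc2)[C@@H]2[C@@]1(C)CC[C@@]2(O)C(C)C | target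

## Summary and risks

Total step count: 15. Longest linear sequence: 15 steps (1 to 23).

Steps most likely to fail:

**Step 7.** Enantiofacial discrimination by the chiral carboxylate may be weak, the siloxyvinyl diazo compound may be lost by electrocyclisation before the carbenoid forms, or the boat-type [3,3] shift may be slow because the angular methyl group is syn to both vinyl groups. The fallback separates the two events and uses an acceptor/acceptor carbenoid. It sets out from diazodione 8, which is cyclised with [Cu(MeCN)4]PF6 and 2,2'-isopropylidenebis(4-tert-butyl-2-oxazoline) (the enantiomer that delivers F1 as drawn; monovalent copper, CH2Cl2, rt) to 1-acetyl-5-methyl-6-[(E)-prop-1-enyl]bicyclo[3.1.0]hexan-2-one F1 (propenyl exo). Kinetic O-silylation of the acetyl group of F1 (LiN(iPr)2, TBSOTf, THF, −78 °C; the ring enol ether cannot enter the rearrangement) then generates 10, which is heated in toluene and comes back to the route at 11.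

**Step 6.** Deprotonation at the tether methylene may compete, giving the regioisomeric enol ether, or the amide base may attack the diazo group. The fallback fixes the regiochemistry by symmetry before the chain is attached. It sets out from pentane-2,4-dione 6, which undergoes diazo transfer (4-acetamidobenzenesulfonyl azide, Et3N, MeCN) to 3-diazopentane-2,4-dione F2. Mono-silylation (TBSOTf, 1 equiv, Et3N, CH2Cl2, 0 °C) gives 4-[(tert-butyldimethylsilyl)oxy]-3-diazopent-4-en-2-one F3, the only possible mono-enol ether. Its lithium enolate (LiN(iPr)2, THF, −78 °C; one enolisable position) is alkylated with bromide 5, which comes back to the route at 9.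

**Step 8.** The ene reaction of the cis-disubstituted alkene may be slow, so that the trisubstituted alkene of the product is oxidised further. The fallback replaces photooxygenation by an oxidative 1,3-transposition and sets out from 11. SeO2 (cat.) with tBuOOH in CH2Cl2 (ene reaction then [2,3] shift) should give the tertiary allylic alcohol 8-[(tert-butyldimethylsilyl)oxy]-6-hydroxy-3a,6-dimethyl-3,3a,6,7-tetrahydroazulen-1(2H)-one F4. Babler–Dauben oxidation with pyridinium chlorochromate, (C5H5NH)[CrO3Cl], buffered with NaOAc, should give the transposed enone 8-[(tert-butyldimethylsilyl)oxy]-3a,6-dimethyl-3,3a-dihydroazulene-1,4(2H,7H)-dione F5. Luche reduction (NaBH4, CeCl3·7H2O, MeOH, −78 °C), with hydride expected to enter anti to the axial angular methyl group, comes back to the route at 13; only this cis alcohol can enter the transannular ketal of step 9.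

Further compounds
F1 | step 7 | 1-acetyl-5-methyl-6-[(E)-prop-1-enyl]bicyclo[3.1.0]hexan-2-one, propenyl exo and cis to the acetyl and 5-methyl groups | O=C1CC[C@@]2(C)[C@H](/C=C/C)[C@@]12C(C)=O
F2 | step 6 | 3-diazopentane-2,4-dione | CC(=O)C(=[N+]=[N-])C(C)=O
F3 | step 6 | 4-[(tert-butyldimethylsilyl)oxy]-3-diazopent-4-en-2-one | C=C(O[Si](C)(C)C(C)(C)C)C(=[N+]=[N-])C(C)=O
F4 | step 8 | 8-[(tert-butyldimethylsilyl)oxy]-6-hydroxy-3a,6-dimethyl-3,3a,6,7-tetrahydroazulen-1(2H)-one, hydroxyl cis to 3a-methyl | CC(C)(C)[Si](C)(C)OC1=C2C(=O)CC[C@@]2(C)C=C[C@](C)(O)C1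
F5 | step 8 | 8-[(tert-butyldimethylsilyl)oxy]-3a,6-dimethyl-3,3a-dihydroazulene-1,4(2H,7H)-dione | CC(C)(C)[Si](C)(C)OC1=C2C(=O)CC[C@@]2(C)C(=O)C=C(C)C1
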